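**Plan**
- Retrosynthetic cuts, in order:
  - the two C–H bonds that turn a CH2=C(aryl)–O–acyl unit into the CH3–CH(aryl)–O–acyl unit;
  - the vinyl C–O bond to the carboxylate oxygen, giving an arylacetylene and the Z-acid;
  - the ketone C(=O)–CH= bond and the aryl–C(sp) bond, giving 5-iodosalicylaldehyde, the isobutenyl Grignard reagent and trimethylsilylacetylene. The acid goes back to 3-methylfuran-2(5H)-one.
- Enabling feature: the only stereocentre is the benzylic carbon that carries H, CH3, the benzene ring and the ester oxygen. In its dehydro form the alkene carbon, that O, the acyl C and the C=O oxygen can close a five-membered chelate with a metal.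
- Forward order: no ring is made (the benzene ring is bought, the butenolide ring is opened). The alkyne goes onto the ring first, then the senecioyl ketone is built. The Z-acid is made separately, acid and alkyne are joined through C–O, and hydrogenation is the last step.
- Stereochemistry: the Z-alkene is inherited from the cis-locked butenolide, and the acid only ever reacts as a nucleophile. The S centre is set by the chiral bisphosphine on rhodium.

Key step: step 8

Assumption: the (S,S)-Me-DuPhos ligand is taken to give the S ester, by analogy with 1-arylvinyl acetates and alpha-aryl enamides. The sense should be checked on the first run, and the (R,R) ligand is equally available.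

**Step 1**
Reactants: 1 5-iodosalicylaldehyde; 2 trimethylsilylacetylene
Product: 3 2-hydroxy-5-[(trimethylsilyl)ethynyl]benzaldehyde
Conditions: PdCl2(PPh3)2 (2 mol %), CuI (4 mol %), Et3N, THF, rt
Reagents that add atoms: none
Why: Sonogashira coupling, routine on halosalicylaldehydes; the iodide is para to the free phenol, so oxidative addition is fast at room temperature and no benzofuran can form.

**Step 2**
Reactants: 3 2-hydroxy-5-[(trimethylsilyl)ethynyl]benzaldehyde
Product: 4 5-ethynyl-2-hydroxybenzaldehyde
Conditions: K2CO3 (2 equiv), MeOH, rt; then 1 M HCl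
Reagents that add atoms: none
Why: Base-mediated protodesilylation of an alkynylsilane, placed at the aldehyde stage so that carbonate and methoxide never meet the later 2-hydroxyaryl enone, which would close to a 2,2-dimethylchroman-4-one by oxa-Michael addition.

**Step 3**
Reactants: 4 5-ethynyl-2-hydroxybenzaldehyde; 5 2-methylprop-1-enylmagnesium bromide (3.3 equiv)
Product: 6 (±)-4-ethynyl-2-(1-hydroxy-3-methylbut-2-en-1-yl)phenol
Conditions: 4 added to 5, THF, 0 °C to rt; sat. aq. NH4Cl, 0 °C; used crude
Reagents that add atoms: none
Why: Grignard 1,2-addition to an aldehyde, in which two equivalents are spent on the phenol and alkyne protons and the third adds to the formyl group; inverse addition keeps the alkenyl reagent in excess over the less nucleophilic alkynylmagnesium, the buffered quench avoids dehydration to the 2,2-dimethylchromene, and the carbinol centre forms racemic and is erased in step 4.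

**Step 4**
Reactants: 6 (±)-4-ethynyl-2-(1-hydroxy-3-methylbut-2-en-1-yl)phenol
Product: 7 1-(5-ethynyl-2-hydroxyphenyl)-3-methylbut-2-en-1-one
Conditions: activated MnO2 (15 equiv), CH2Cl2, rt
Reagents that add atoms: none
Why: MnO2 oxidation of an alcohol that is both allylic and benzylic, under neutral heterogeneous conditions that should leave the phenol and the terminal alkyne untouched and give a ketone stabilised by the OH···O=C hydrogen bond.

**Step 5**
Reactants: 8 3-methylfuran-2(5H)-one
Product: 11 4-methoxybenzyl (Z)-4-acetoxy-2-methylbut-2-enoate, via potassium (Z)-4-hydroxy-2-methylbut-2-enoate 9 (not isolated), via 4-methoxybenzyl (Z)-4-hydroxy-2-methylbut-2-enoate 10 (not isolated)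
Conditions: aq. KOH (1.0 equiv), THF, 0 °C to rt, evaporate, toluene azeotrope; PMBCl, cat. Bu4NI, DMF, rt; then Ac2O, pyridine, cat. DMAP, 0 °C to rt
Reagents that add atoms: potassium hydroxide [K+].[OH-]; 4-methoxybenzyl chloride COc1ccc(CCl)cc1; acetic anhydride CC(=O)OC(C)=O
Why: Lactone saponification, SN2 O-alkylation of the carboxylate and DMAP-catalysed acetylation in one flask; the ring fixes the Z geometry, the free hydroxy acid that would relactonise is never generated, and the hydroxy ester is capped before it can close back.

**Step 6**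
Reactants: 11 4-methoxybenzyl (Z)-4-acetoxy-2-methylbut-2-enoate
Product: 12 (Z)-4-acetoxy-2-methylbut-2-enoic acid
Conditions: TFA (10 vol %), anisole (3 equiv), CH2Cl2, 0 °C
Reagents that add atoms: none
Why: Acidolysis of a 4-methoxybenzyl ester, with the benzylic cation trapped by anisole in a Friedel–Crafts alkylation; the primary, electron-poor allylic acetate and the Z-alkene should be inert to cold TFA, and the acetyl cap blocks lactonisation.

**Step 7**
Reactants: 7 1-(5-ethynyl-2-hydroxyphenyl)-3-methylbut-2-en-1-one; 12 (Z)-4-acetoxy-2-methylbut-2-enoic acid (1.2 equiv)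
Product: 13 1-[4-hydroxy-3-(3-methylbut-2-enoyl)phenyl]vinyl (Z)-4-acetoxy-2-methylbut-2-enoate
Conditions: [RuCl2(p-cymene)]2 (1 mol %), P(2-furyl)3 (2 mol %), Na2CO3 (4 mol %), toluene, 50 °C
Reagents that add atoms: none
Why: Ruthenium-catalysed Markovnikov hydro-acyloxylation of a terminal alkyne, in which the carboxylate attacks the internal carbon of the Ru-bound alkyne; the acid acts as nucleophile and is never activated, the weakly nucleophilic phosphine should not isomerise the Z-enoate, and the hydrogen-bonded phenol stays protonated beside the much stronger carboxylic acid.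

**Step 8**
Reactants: 13 1-[4-hydroxy-3-(3-methylbut-2-enoyl)phenyl]vinyl (Z)-4-acetoxy-2-methylbut-2-enoate
Product: 14 (S)-1-[4-hydroxy-3-(3-methylbut-2-enoyl)phenyl]ethyl (Z)-4-acetoxy-2-methylbut-2-enoate
Conditions: [Rh(cod)((S,S)-Me-DuPhos)]BF4 (2 mol %), H2 (4 bar), degassed THF, rt, stopped at full conversion of 13
Reagents that add atoms: none
Why: This is a rhodium-catalysed asymmetric hydrogenation of a 1-arylvinyl carboxylate, the oxygen counterpart of enamide hydrogenation and a known substrate class for cationic Rh–bisphospholane catalysts. Once cod has been hydrogenated off, the CH2=C alkene and the carbonyl oxygen of its own acyloxy group bind Rh(I) as a five-membered chelate; oxidative addition of H2, migratory insertion and reductive elimination then put both hydrogens on one face, making the C–H bond at the benzylic carbon and one C–H bond of the new methyl group. No ring is closed. The single new stereocentre is controlled by the C2-symmetric ligand alone, whose blocked quadrants decide which face of the chelated alkene is turned over, and the (S,S) ligand should lead to S. The step needs chemoselectivity for one of three alkenes: only the enol-ester alkene is 1,1-disubstituted and able to chelate, whereas the butenoate and senecioyl alkenes are trisubstituted, conjugated to carbonyl groups and lack a donor in the right place, and this catalyst family is known to spare such alkenes at low pressure. THF in place of an alcohol prevents solvolysis of the para-hydroxybenzylic ester, and because nothing follows this step the centre cannot be scrambled later.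

**Compound list**
1 | 5-iodosalicylaldehyde | O=Cc1cc(I)ccc1O | starting material
2 | trimethylsilylacetylene | C#C[Si](C)(C)C | starting material
3 | 2-hydroxy-5-[(trimethylsilyl)ethynyl]benzaldehyde | O=Cc1cc(C#C[Si](C)(C)C)ccc1O | intermediate
4 | 5-ethynyl-2-hydroxybenzaldehyde | O=Cc1cc(C#C)ccc1O | intermediate
5 | 2-methylprop-1-enylmagnesium bromide | CC(C)=C[Mg]Br | starting material
6 | (±)-4-ethynyl-2-(1-hydroxy-3-methylbut-2-en-1-yl)phenol | CC(C)=CC(O)c1cc(C#C)ccc1O | intermediate
7 | 1-(5-ethynyl-2-hydroxyphenyl)-3-methylbut-2-en-1-one | CC(C)=CC(=O)c1cc(C#C)ccc1O | intermediate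
8 | 3-methylfuran-2(5H)-one | CC1=CCOC1=O | starting material
9 | potassium (Z)-4-hydroxy-2-methylbut-2-enoate (not isolated) | OC/C=C(/C)C(=O)[O-].[K+] | intermediate
10 | 4-methoxybenzyl (Z)-4-hydroxy-2-methylbut-2-enoate (not isolated) | OC/C=C(/C)C(=O)OCc1ccc(OC)cc1 | intermediate
11 | 4-methoxybenzyl (Z)-4-acetoxy-2-methylbut-2-enoate | CC(=O)OC/C=C(/C)C(=O)OCc1ccc(OC)cc1 | intermediate
12 | (Z)-4-acetoxy-2-methylbut-2-enoic acid | CC(=O)OC/C=C(/C)C(=O)O | intermediate
13 | 1-[4-hydroxy-3-(3-methylbut-2-enoyl)phenyl]vinyl (Z)-4-acetoxy-2-methylbut-2-enoate | CC(=O)OC/C=C(/C)C(=O)OC(=C)c1ccc(O)c(C(=O)C=C(C)C)c1 | intermediate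
14 | (S)-1-[4-hydroxy-3-(3-methylbut-2-enoyl)phenyl]ethyl (Z)-4-acetoxy-2-methylbut-2-enoate | CC(=O)OC/C=C(/C)C(=O)O[C@@H](C)c1ccc(O)c(C(=O)C=C(C)C)c1 | target

Total step count: 8. Longest linear sequence: 6 (steps 1, 2, 3, 4, 7, 8).

**Steps most likely to fail**

**Step 8.** Facial discrimination may be poorer than with simple enol acetates because the acyl group is larger and unsaturated. The two trisubstituted alkenes may be slowly saturated on long exposure. Turnover may drop if rhodium is held by the electron-rich arene or the acylphenol.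

The fallback sets the centre by ketone reduction. It sets out from 7 and comes back at 14. Markovnikov hydration of the alkyne of 7 (cat. Ph3PAuNTf2, aqueous dioxane) should give 1-(5-acetyl-2-hydroxyphenyl)-3-methylbut-2-en-1-one F1. Noyori transfer hydrogenation with RuCl(p-cymene)[(R,R)-TsDPEN] in HCO2H/Et3N should reduce the non-chelated acetyl group in preference to the hydrogen-bonded enone. This would give (R)-1-[2-hydroxy-5-(1-hydroxyethyl)phenyl]-3-methylbut-2-en-1-one F2. A Mitsunobu esterification with 12 (PPh3, DIAD, toluene, −20 °C) then inverts the carbinol to 14, again with the acid as nucleophile.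

**Step 7.** Regiochemistry may leak to the linear enol ester through a ruthenium vinylidene. The catalyst may be sequestered by O,O-chelation of the 2-acylphenol, and the alkyne may dimerise.

The fallback masks the chelating phenol and changes the mode of alkyne activation to an outer-sphere π-acid addition, which cannot pass through a vinylidene. It sets out from 7 and comes back at 13. Silylation (TBSOTf, 2,6-lutidine, CH2Cl2, 0 °C) should give 1-{2-[(tert-butyldimethylsilyl)oxy]-5-ethynylphenyl}-3-methylbut-2-en-1-one F3. Gold(I)-catalysed addition of 12 (Ph3PAuCl/AgOTf, dry toluene, 60 °C) should give 1-{4-[(tert-butyldimethylsilyl)oxy]-3-(3-methylbut-2-enoyl)phenyl}vinyl (Z)-4-acetoxy-2-methylbut-2-enoate F4. Et3N·3HF in THF then frees the phenol to 13. At this stage there is no benzylic leaving group that a phenoxide could expel.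

**Step 5.** The hydroxy ester may close back to the lactone before it is acetylated. Alkylation of the salt may be incomplete, and the double bond may migrate under base during the saponification.

The fallback traps the salt by silylation and postpones the acetate to the end. It sets out from 9 and comes back at 14. Dry 9 is silylated on both oxygens (TBSCl, imidazole, DMF) to tert-butyldimethylsilyl (Z)-4-[(tert-butyldimethylsilyl)oxy]-2-methylbut-2-enoate F5. K2CO3 in aqueous MeOH–THF should cleave only the silyl ester, giving (Z)-4-[(tert-butyldimethylsilyl)oxy]-2-methylbut-2-enoic acid F6. F6 takes the place of 12 in the ruthenium-catalysed addition to 7, giving 1-[4-hydroxy-3-(3-methylbut-2-enoyl)phenyl]vinyl (Z)-4-[(tert-butyldimethylsilyl)oxy]-2-methylbut-2-enoate F7. The same rhodium hydrogenation then gives (S)-1-[4-hydroxy-3-(3-methylbut-2-enoyl)phenyl]ethyl (Z)-4-[(tert-butyldimethylsilyl)oxy]-2-methylbut-2-enoate F8. HF·pyridine in THF at 0 °C frees (S)-1-[4-hydroxy-3-(3-methylbut-2-enoyl)phenyl]ethyl (Z)-4-hydroxy-2-methylbut-2-enoate F9. This is acetylated at once (Ac2O, pyridine, 0 °C) to 14; the hydrogen-bonded phenol should react more slowly than the primary alcohol.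

**Further compounds**
F1 | step 8 | 1-(5-acetyl-2-hydroxyphenyl)-3-methylbut-2-en-1-one | CC(=O)c1ccc(O)c(C(=O)C=C(C)C)c1
F2 | step 8 | (R)-1-[2-hydroxy-5-(1-hydroxyethyl)phenyl]-3-methylbut-2-en-1-one | O[C@H](C)c1ccc(O)c(C(=O)C=C(C)C)c1
F3 | step 7 | 1-{2-[(tert-butyldimethylsilyl)oxy]-5-ethynylphenyl}-3-methylbut-2-en-1-one | CC(C)=CC(=O)c1cc(C#C)ccc1O[Si](C)(C)C(C)(C)C
F4 | step 7 | 1-{4-[(tert-butyldimethylsilyl)oxy]-3-(3-methylbut-2-enoyl)phenyl}vinyl (Z)-4-acetoxy-2-methylbut-2-enoate | CC(=O)OC/C=C(/C)C(=O)OC(=C)c1ccc(O[Si](C)(C)C(C)(C)C)c(C(=O)C=C(C)C)c1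
F5 | step 5 | tert-butyldimethylsilyl (Z)-4-[(tert-butyldimethylsilyl)oxy]-2-methylbut-2-enoate | CC(C)(C)[Si](C)(C)OC/C=C(/C)C(=O)O[Si](C)(C)C(C)(C)C
F6 | step 5 | (Z)-4-[(tert-butyldimethylsilyl)oxy]-2-methylbut-2-enoic acid | CC(C)(C)[Si](C)(C)OC/C=C(/C)C(=O)O
F7 | step 5 | 1-[4-hydroxy-3-(3-methylbut-2-enoyl)phenyl]vinyl (Z)-4-[(tert-butyldimethylsilyl)oxy]-2-methylbut-2-enoate | CC(C)(C)[Si](C)(C)OC/C=C(/C)C(=O)OC(=C)c1ccc(O)c(C(=O)C=C(C)C)c1
F8 | step 5 | (S)-1-[4-hydroxy-3-(3-methylbut-2-enoyl)phenyl]ethyl (Z)-4-[(tert-butyldimethylsilyl)oxy]-2-methylbut-2-enoate | CC(C)(C)[Si](C)(C)OC/C=C(/C)C(=O)O[C@@H](C)c1ccc(O)c(C(=O)C=C(C)C)c1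
F9 | step 5 | (S)-1-[4-hydroxy-3-(3-methylbut-2-enoyl)phenyl]ethyl (Z)-4-hydroxy-2-methylbut-2-enoate | OC/C=C(/C)C(=O)O[C@@H](C)c1ccc(O)c(C(=O)C=C(C)C)c1
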